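**Remark on the chemistry (assumption):** the target is read as (S)-20-methyldocosyl 2,3-dihydroxybenzoate (C30H52O4). The building-block structures were compared with it and no discrepancy was found. The R alkene 8 and the S alkane 9 have the same spatial arrangement; only the CIP rank of vinyl or ethyl against the long chain differs. The (R,Rp) antipode of the ligand is assumed to be the one that delivers R, and this would be confirmed on a short-chain model before material is committed.

## Structural features

Gentiside B is the ester of 2,3-dihydroxybenzoic acid (benzene ring A, the only ring) with an anteiso C23 alcohol: the carboxyl oxygen is bound to C1 of an unbranched saturated chain C1–C22 that carries one methyl group on C20. C20 is the only stereocentre (S). It has no neighbouring stereocentre and no functional group within nineteen methylene units, and its substituents are H, CH3, the ethyl group C21–C22 and the chain carbon C19. The fragile part is the head group: the free catechol on ring A is oxidised easily in base and air and chelates metals, and the salicylate-type ester should not meet hydroxide or strong nucleophiles; the chain itself is inert. The real difficulty is C20, because a reagent has to distinguish methyl from ethyl at a centre with no nearby handle, and because stereo-, regio- and chain-length isomers of such a waxy lipid cannot be separated at the end. The key step exploits the fact that C21–C22 can be written as a vinyl group: C20 then becomes an allylic methine, C20–C21–C22 an allyl unit, and the C20–CH3 bond can be made by SN2' methylation of an allylic bromide at C22, where a catalyst only has to choose between the two faces of planar C20. The ester oxygen at C1 can be carried through the sequence as a primary chloride, which survives Grignard and copper chemistry at low temperature and lets the acid be attached last, as its carboxylate, without protecting the catechol.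

## Logic of the disconnections

**13 to 9 and 10.** The first cut is the O–C1 bond of the ester in 13. Cutting on the alkyl side of the ester oxygen makes the forward step an alkylation of a carboxylate. The carboxylic acid of 10 is far more acidic than its two phenols, so it can be addressed alone and ring A needs no protecting groups. The gain is that the aromatic head group enters in the last step and never meets an organometallic or a reducing agent. The demand is a base weak enough to leave the phenols protonated, iodide catalysis to make the C1–Cl bond of 9 reactive enough (through 12), and exclusion of oxygen.

**9 to 8.** No bond is cut; the C21–C22 ethyl group of 9 is traced back to the vinyl group of 8. This makes C20 allylic and exposes the SN2' retron. The forward reduction must add H2 across C21=C22 without moving the double bond to C20=C21, which would flatten C20 and racemise it. A concerted, metal-free hydrogen transfer is therefore planned, and it is placed before the catechol is attached. The terminal alkene of 8 is also the last point at which a linear regioisomer, an internal alkene, can still be removed.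

**8 to 6 and 7.** The strategic cut is the C20–CH3 bond, made with allylic transposition: the methyl group is 7, the double bond returns to C20=C21, and bromide sits on C22 in 6. The stereocentre disappears and the precursor is an achiral linear chain; all stereochemical information then comes from a chiral copper catalyst. The forward step must deliver methyl to C20 and not to C22, to one face of C20 only, and must leave the C1–Cl bond alone. It also needs 6 as the pure E isomer, because the Z isomer is expected to react with a different, probably opposite, facial preference. The skeleton and leaving groups of 6 are kept; what is tightened is the specification of its geometric purity.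

**6 to 4 and 5.** 6 is cut at the C20=C21 double bond by a cross-metathesis transform; 5 supplies C21, C22 and the bromide. One step replaces an olefination, reduction and bromination sequence. The forward step must favour the E alkene, avoid homodimerisation of 4, and avoid migration of the double bond along the chain, which would give homologues that cannot be removed.

**4 to 1 and 2.** 4 is cut at C10–C11 into 2 (C1–C10, chlorine on C1) and the organomagnesium 3 derived from 1 (C11–C21). Both pieces are commercial and of similar size. The bromine and chlorine pair of 2 lets one end couple while the other survives to the last step. The forward coupling must discriminate C–Br from C–Cl and keep Wurtz-type side coupling low.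

## Other disconnections considered

**Alternative 1:** The cut is the C19–C20 bond. In the forward direction racemic 2-(1-chloroethyl)-4,4,5,5-tetramethyl-1,3,2-dioxaborolane (A1) and [19-(benzyloxy)nonadecyl]zinc iodide (A2) would be joined by NiBr2·diglyme and a chiral N,N'-dimethyl-1,2-diarylethane-1,2-diamine. The product would be the secondary boronic ester (R)-2-[21-(benzyloxy)henicosan-2-yl]-4,4,5,5-tetramethyl-1,3,2-dioxaborolane (A3).
- In its favour: the coupling is enantioconvergent, so a cheap racemic C2 electrophile is used in full. Both enantiomers of A1 pass through the same α-boryl radical, and the nickel complex has to tell a boryl group from a methyl group, which differ far more than methyl and ethyl. There is no branched or linear question and no cryogenic step.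
- Against it here: C20 of A3 carries boron where the target has ethyl, so a stereospecific two-carbon C–C bond formation must follow (Zweifel vinylation with retention and then saturation, or two Matteson homologations and a protodeboronation). The benzyl ether must then be cleaved to (S)-20-methyldocosan-1-ol (A4), and the hydroxyl group of A4 must be turned into a leaving group before the unprotected acid can be attached. A2 needs a C19 ω-benzyloxy iodide whose assembly is at least as long as steps 1 and 2, and a waxy long-chain alkylzinc such as A2 is awkward in the polar solvents this coupling prefers.
- Comparison: on mechanism the two plans are equals, since in both a chiral catalyst creates C20 from achiral or racemic material. Alternative 1 is the better plan on regiochemistry, having none to control, and on the size of the difference the ligand must read. On structure the chosen plan is better: it places carbon exactly where the target has it, whereas A3 needs boron exchanged for carbon, and the Zweifel variant would only re-create a vinyl group on C20, the same latent-ethyl device by a longer road. On step economy alternative 1 needs about four operations after its key step against two here.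

**Alternative 2:** The cut is the C17–C18 bond. In the forward direction (S)-4-methylhexanoic acid (A5) and 18-methoxy-18-oxooctadecanoic acid, the monomethyl ester of octadecanedioic acid (A6), would be co-electrolysed at a platinum anode in partly neutralised methanol. The two primary radicals left after loss of CO2 would combine to methyl (S)-20-methyldocosanoate (A7), which would then be reduced to A4, activated and esterified.
- In its favour: the configuration of C20 is bought with A5 and is not at risk, because the radical is formed two carbons away from it. No chiral catalyst, alkene geometry or regiochemistry is involved; A6 is a catalogue compound and the only reagent is current.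
- Against it here: radical–radical combination is statistical, so A7 must be accompanied by both symmetrical dimers (a C10 hydrocarbon and a C34 diester). One acid, either the valuable A5 or the poorly methanol-soluble A6, has to be used in excess and partly wasted. Over-oxidation of the radicals to cations would add ethers and alkenes of similar chain length. The optical purity of A5 is that of its natural C5 precursor and is hard to raise, and three further steps follow the coupling.
- Comparison: alternative 2 is the better plan on stereochemical certainty, and on structure it is the equal of the chosen plan, since both join two pieces of comparable size far from the head group. On mechanism it is weaker, because an unselective radical–radical combination gives a statistical mixture where the chosen plan relies on a catalyst-controlled substitution, and purification of A7 suffers accordingly. On step economy, with A5 bought, alternative 2 needs four steps against five and is slightly the better; it needs one more step after its key step, and if A5 has to be prepared its total length is comparable to or above the five steps chosen here.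

**Alternative 3:** No skeletal bond is cut; the C1–O bond is traced back to a C1–H bond of the parent hydrocarbon. In the forward direction (S)-3-methyldocosane (A8) would react with bis(pinacolato)diboron A9 under [Ir(cod)OMe]2 and a 2-methyl-substituted phenanthroline ligand in an inert cycloalkane solvent. A9 would be the boron source, and the product would be (S)-4,4,5,5-tetramethyl-2-(20-methyldocosyl)-1,3,2-dioxaborolane (A10), whose C–B bond would be oxidised to the C–O bond of A4.
- In its favour: A8 should be available in one copper-catalysed coupling of a chiral-pool C5 Grignard reagent with a C18 halide. The stereocentre is bought, stays far from every reactive site, and no functional group is carried through the chain assembly. On paper this is the shortest route.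
- Against it here: A8 has three methyl groups. The branch methyl on C20 is shielded, but the methyl of the ethyl group (C22 of the target) is only β to the branch and is expected to compete with the remote unbranched terminus. Borylation there would give a constitutional isomer of A10 of identical polarity, and finally an isomer of the target that cannot be removed. Alkane borylation also works best with the alkane in excess; with the solid C23 alkane A8 as limiting partner and A9 in excess, conversion, double borylation and recovery become issues.
- Comparison: alternative 3 is the better plan on step economy and on stereochemical security. On mechanism it is the equal of the chosen plan, in that the decisive selectivity is left to a catalyst. On structure it is weaker in what it asks of that catalyst: a choice between two nearly equivalent CH3 termini of A8, for which only a small steric bias exists. The chosen plan asks for a branched and facial selectivity the copper catalyst is suited to, and its minor regioisomer can be removed as an internal alkene.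

Key step: step 3

## Route

Step 1
Reactants: 1 11-bromoundec-1-ene; 2 1-bromo-10-chlorodecane
Product: 4 21-chlorohenicos-1-ene, via undec-10-enylmagnesium bromide 3 (not isolated)
Conditions: 1, Mg turnings, THF, 40 °C; then added to 2 (1.1 equiv), Li2CuCl4 (3 mol %), THF, −10 °C to rt
Reagents that add atoms: magnesium, [Mg] (carried by intermediate 3 only)
Why: Copper-catalysed sp3–sp3 cross-coupling of a primary alkyl Grignard reagent with a primary alkyl bromide (Kochi-type, Li2CuCl4); the C–Br bond of 2 is displaced far faster than its C–Cl bond, so the chloride is carried on as the latent C1 electrophile, and the terminal alkene is inert. Surplus 2 is distilled off and hydrocarbon by-products of Grignard formation are removed on silica.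

Step 2
Reactants: 4 21-chlorohenicos-1-ene; 5 (E)-1,4-dibromobut-2-ene
Product: 6 (E)-1-bromo-22-chlorodocos-2-ene
Conditions: 5 (3 equiv), second-generation Hoveyda–Grubbs catalyst RuCl2(H2IMes)(=CH-C6H4-2-OiPr), C31H38Cl2N2ORu (3 mol %), 1,4-benzoquinone (10 mol %), CH2Cl2, reflux; recrystallised from pentane at −30 °C
Reagents that add atoms: none
Why: Olefin cross-metathesis of a terminal alkene with an excess of a symmetrical 1,4-disubstituted but-2-ene; reversible carbene exchange should lead to the more stable E alkene, the excess of 5 suppresses homodimerisation of 4, and benzoquinone intercepts ruthenium hydrides that would move the double bond along the chain. Low-temperature recrystallisation should raise the E content, which matters because geometric purity becomes enantiomeric purity in step 3.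

Step 3
Reactants: 6 (E)-1-bromo-22-chlorodocos-2-ene; 7 methylmagnesium bromide
Product: 8 (R)-22-chloro-3-methyldocos-1-ene
Conditions: CuBr·SMe2 (5 mol %), (R,Rp)-Taniaphos, (Rp)-1-[(R)-α-(dimethylamino)-2-(diphenylphosphino)benzyl]-2-(diphenylphosphino)ferrocene, C43H39FeNP2 (6 mol %), 7 (3 M in Et2O, 1.3 equiv), CH2Cl2, −78 °C, 6 in CH2Cl2 added over 2 h; MeOH quench at −78 °C
Reagents that add atoms: none
Why: Copper-catalysed asymmetric allylic alkylation, an enantioselective SN2' substitution of a linear aliphatic (E)-allylic bromide by a Grignard reagent, is the closest known reaction type and covers exactly this substrate class. Transmetalation of 7 to the ligated monovalent copper bromide gives a chiral methylcopper·MgBr2 species that binds the C2=C3 alkene of 6 and adds oxidatively at C3 (C20 of the target) anti to the departing C1 bromide, giving a σ-allyl complex of trivalent copper. In non-coordinating CH2Cl2 at −78 °C reductive elimination from this C3-bound species should outrun its σ–π–σ shift to the C1-bound isomer, so the C3–CH3 bond forms, the double bond moves to C1=C2 and the branched product results; no ring is closed. The one new stereocentre is under catalyst control: the ferrocenyl diphosphine makes the two faces of planar C3 diastereotopic in the π-complex, and methyl delivery to the Re face of C3 gives R. The (R,Rp) ligand is taken as the antipode with this preference by analogy with simple (E)-allylic bromides; both antipodes are available and the sense would be confirmed on a short-chain model first. The step needs branched over linear regioselectivity, face selectivity and chemoselectivity for the allylic bromide over the primary chloride; the unhindered linear E alkene, the bromide leaving group and the inertness of a primary C–Cl bond to methylmagnesium and methylcopper species at −78 °C secure them. Slow addition of 6 keeps its stationary concentration low, which suppresses ligand-free background methylation and keeps the waxy substrate in solution. Any linear isomer, an internal alkene, would be removed on AgNO3-impregnated silica at this stage, before step 4 makes it inseparable.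

Step 4
Reactants: 8 (R)-22-chloro-3-methyldocos-1-ene
Product: 9 (S)-1-chloro-20-methyldocosane
Conditions: 2-nitrobenzenesulfonylhydrazide (NBSH, 5 equiv in portions), Et3N, CH2Cl2, rt
Reagents that add atoms: none
Why: Diimide reduction: HN=NH released from the sulfonylhydrazide transfers two hydrogens to the monosubstituted alkene in a concerted syn manner; with no metal hydride present the double bond cannot migrate to C20, so the stereocentre is untouched, and the primary chloride is inert at room temperature. The descriptor changes from R to S only because ethyl ranks below the long chain whereas vinyl ranked above it.

Step 5
Reactants: 9 (S)-1-chloro-20-methyldocosane; 10 2,3-dihydroxybenzoic acid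
Product: 13 gentiside B [(S)-20-methyldocosyl 2,3-dihydroxybenzoate], via potassium 2,3-dihydroxybenzoate 11 (not isolated), via (S)-1-iodo-20-methyldocosane 12 (not isolated)
Conditions: 10 (3 equiv), KHCO3 (2.5 equiv), NaI (0.5 equiv), DMF/THF, 70 °C, Ar
Reagents that add atoms: potassium hydrogencarbonate, [K+].OC([O-])=O (potassium carried by intermediate 11 only); sodium iodide, [Na+].[I-] (iodine carried by intermediate 12 only)
Why: SN2 O-alkylation of a carboxylate with in situ Finkelstein activation: hydrogencarbonate deprotonates only the carboxylic acid of 10, iodide turns 9 into the more reactive 12, and the carboxylate of 11 displaces iodide at C1. No bond to C20 is involved; keeping the acid in excess over the base and excluding air should hold ether formation and catechol oxidation down.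

## Compound list

1 | 11-bromoundec-1-ene | C=CCCCCCCCCCBr | starting material
2 | 1-bromo-10-chlorodecane | ClCCCCCCCCCCBr | starting material
3 | undec-10-enylmagnesium bromide | C=CCCCCCCCCC[Mg]Br | intermediate
4 | 21-chlorohenicos-1-ene | C=CCCCCCCCCCCCCCCCCCCCCl | intermediate
5 | (E)-1,4-dibromobut-2-ene | BrC/C=C/CBr | starting material
6 | (E)-1-bromo-22-chlorodocos-2-ene | ClCCCCCCCCCCCCCCCCCCC/C=C/CBr | intermediate
7 | methylmagnesium bromide | C[Mg]Br | starting material
8 | (R)-22-chloro-3-methyldocos-1-ene | C=C[C@H](C)CCCCCCCCCCCCCCCCCCCCl | intermediate
9 | (S)-1-chloro-20-methyldocosane | CC[C@H](C)CCCCCCCCCCCCCCCCCCCCl | intermediate
10 | 2,3-dihydroxybenzoic acid | OC(=O)c1cccc(O)c1O | starting material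
11 | potassium 2,3-dihydroxybenzoate | [K+].[O-]C(=O)c1cccc(O)c1O | intermediate
12 | (S)-1-iodo-20-methyldocosane | CC[C@H](C)CCCCCCCCCCCCCCCCCCCI | intermediate
13 | gentiside B, (S)-20-methyldocosyl 2,3-dihydroxybenzoate | CC[C@H](C)CCCCCCCCCCCCCCCCCCCOC(=O)c1cccc(O)c1O | target

## Step count and risks

Total step count: 5. Longest linear sequence: 5 steps (1 to 4 to 6 to 8 to 9 to 13).

**Step 3 (key step).** The most likely failure is loss of enantiomeric purity. It could come from residual Z isomer in 6, from ligand-free or uncatalysed background methylation when substrate accumulates, or from partial crystallisation of the C22 bromide out of CH2Cl2 at −78 °C. Crystallisation slows the catalysed path and invites warming, and warming allows σ-allyl isomerisation and erodes the branched selectivity. The enantiomeric purity is also hard to read on an unfunctionalised chain, so an aliquot of 8 would have to be degraded at the vinyl group and derivatised (for example as a Mosher ester) for analysis.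
Fallback (chiral pool in place of asymmetric catalysis), setting out from 2 and returning at 9: (S)-1-bromo-2-methylbutane F1 is converted with Mg in THF into (S)-2-methylbutylmagnesium bromide F2. F2 is coupled with an excess of 1,8-dibromooctane F3 under Li2CuCl4 to give, after distillation, (S)-1-bromo-10-methyldodecane F4. F4 is converted into (S)-(10-methyldodecyl)magnesium bromide F5, which is coupled with 2 under the conditions of step 1 to give 9 directly. C20 is then bought with F1 and no bond to it is made or broken; the price is that the optical purity is that of commercial F1, and the route no longer uses the chosen disconnection.

**Step 2.** The most likely failures are incomplete E selectivity (the metathesis equilibrium leaves some Z isomer), chain walking of the double bond by ruthenium hydride species before metathesis (giving one-carbon homologues that cannot be separated), and homodimerisation of 4.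
Fallback (stepwise E-selective olefination), setting out from 4 and returning at 6: ozonolysis of 4 (O3, CH2Cl2, −78 °C; then PPh3) gives 20-chloroicosanal F6. Horner–Wadsworth–Emmons reaction with triethyl phosphonoacetate and NaH in THF gives ethyl (E)-22-chlorodocos-2-enoate F7, which can be recrystallised to geometric purity. Reduction with diisobutylaluminium hydride (CH2Cl2, −78 °C) gives (E)-22-chlorodocos-2-en-1-ol F8, and Appel bromination (CBr4, PPh3, CH2Cl2, 0 °C) returns 6.

**Step 4.** The most likely failure is incomplete saturation, because diimide disproportionates in competition with hydrogen transfer; residual 8 has the same polarity as 9, although it can be held back on AgNO3-impregnated silica.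
Fallback (change of order and of reduction type), setting out from 8 and returning at 13: 8 is first esterified with 10 under the conditions of step 5, by way of 11 and of (R)-22-iodo-3-methyldocos-1-ene F9, to give (R)-20-methyldocos-21-en-1-yl 2,3-dihydroxybenzoate F10. The vinyl group of this polar, easily purified ester is then hydrogenated homogeneously (H2 1 atm, RhCl(PPh3)3, toluene/EtOH, rt) to give 13; this catalyst saturates monosubstituted alkenes with little tendency to move the double bond.

**Step 5.** The most likely failures are competing alkylation at a phenolic oxygen of ring A, slow heterogeneous displacement at a waxy C23 chloride in DMF, and oxidative darkening of the catechol if air is admitted.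
Fallback (protected head group), setting out from 9 and returning at 13: 2,3-bis(benzyloxy)benzoic acid F11 is alkylated with 9 (Cs2CO3, 0.6 equiv per acid, NaI, DMF, 80 °C; 12 is again the transient electrophile) to give (S)-20-methyldocosyl 2,3-bis(benzyloxy)benzoate F12. Hydrogenolysis (H2, Pd/C, EtOAc/THF, rt) removes both benzyl groups and gives 13. Palladium is harmless at this point because the chain no longer contains a double bond.

## Further compounds

F1 | step 3 | (S)-1-bromo-2-methylbutane | CC[C@H](C)CBr
F2 | step 3 | (S)-2-methylbutylmagnesium bromide | CC[C@H](C)C[Mg]Br
F3 | step 3 | 1,8-dibromooctane | BrCCCCCCCCBr
F4 | step 3 | (S)-1-bromo-10-methyldodecane | CC[C@H](C)CCCCCCCCCBr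
F5 | step 3 | (S)-(10-methyldodecyl)magnesium bromide | CC[C@H](C)CCCCCCCCC[Mg]Br
F6 | step 2 | 20-chloroicosanal | O=CCCCCCCCCCCCCCCCCCCCCl
F7 | step 2 | ethyl (E)-22-chlorodocos-2-enoate | CCOC(=O)/C=C/CCCCCCCCCCCCCCCCCCCCl
F8 | step 2 | (E)-22-chlorodocos-2-en-1-ol | OC/C=C/CCCCCCCCCCCCCCCCCCCCl
F9 | step 4 | (R)-22-iodo-3-methyldocos-1-ene | C=C[C@H](C)CCCCCCCCCCCCCCCCCCCI
F10 | step 4 | (R)-20-methyldocos-21-en-1-yl 2,3-dihydroxybenzoate | C=C[C@H](C)CCCCCCCCCCCCCCCCCCCOC(=O)c1cccc(O)c1O
F11 | step 5 | 2,3-bis(benzyloxy)benzoic acid | OC(=O)c1cccc(OCc2ccccc2)c1OCc1ccccc1
F12 | step 5 | (S)-20-methyldocosyl 2,3-bis(benzyloxy)benzoate | CC[C@H](C)CCCCCCCCCCCCCCCCCCCOC(=O)c1cccc(OCc2ccccc2)c1OCc1ccccc1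
A1 | alternative 1 | racemic 2-(1-chloroethyl)-4,4,5,5-tetramethyl-1,3,2-dioxaborolane | CC(Cl)B1OC(C)(C)C(C)(C)O1
A2 | alternative 1 | [19-(benzyloxy)nonadecyl]zinc iodide | I[Zn]CCCCCCCCCCCCCCCCCCCOCc1ccccc1
A3 | alternative 1 | (R)-2-[21-(benzyloxy)henicosan-2-yl]-4,4,5,5-tetramethyl-1,3,2-dioxaborolane | CC1(C)OB(OC1(C)C)[C@H](C)CCCCCCCCCCCCCCCCCCCOCc1ccccc1
A4 | alternative 1 | (S)-20-methyldocosan-1-ol | CC[C@H](C)CCCCCCCCCCCCCCCCCCCO
A5 | alternative 2 | (S)-4-methylhexanoic acid | CC[C@H](C)CCC(=O)O
A6 | alternative 2 | 18-methoxy-18-oxooctadecanoic acid (octadecanedioic acid monomethyl ester) | COC(=O)CCCCCCCCCCCCCCCCC(=O)O
A7 | alternative 2 | methyl (S)-20-methyldocosanoate | CC[C@H](C)CCCCCCCCCCCCCCCCCCC(=O)OC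
A8 | alternative 3 | (S)-3-methyldocosane | CC[C@H](C)CCCCCCCCCCCCCCCCCCC
A9 | alternative 3 | bis(pinacolato)diboron | CC1(C)OB(OC1(C)C)B1OC(C)(C)C(C)(C)O1
A10 | alternative 3 | (S)-4,4,5,5-tetramethyl-2-(20-methyldocosyl)-1,3,2-dioxaborolane | CC[C@H](C)CCCCCCCCCCCCCCCCCCCB1OC(C)(C)C(C)(C)O1
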